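**Assumptions.** The SMILES is read as (2S,5S,9S,10R,12S,13R) in labdane numbering: the normal labdane series of (+)-sclareolide (5α-H, 9α-H, 10β-Me), an equatorial 2α-Cl, and a 12,13-syn hydroxy-succinimide. The N-chloroamide reagent (step 1) and the Co(III)–salen precatalyst (step 5) are each made in one routine operation from purchased materials and are not counted as steps.

## Retrosynthetic overview

1. C12–C13 disconnection: haterumaimide G ⇒ keto-aldehyde 10 + maleimide 11, joined by a new Ni-catalysed reductive syn-coupling that sets C12 and C13.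
2. The 6-oxo-8(17)-ene unit of 10 ⇒ conjugated 7-en-6-one 7 by kinetic deconjugation; the C6 ketone comes from allylic oxidation of a Δ7 "relay" alkene 6.
3. Alkene 6 ⇒ tertiary alcohol 4 ⇒ 2α-chlorosclareolide 2 (lactone reduction, protection, dehydration, alkene isomerisation).
4. C2–Cl ⇒ site-selective radical C–H chlorination of (+)-sclareolide 1.
5. Ring order: the trans-decalin (rings A/B; C5, C9, C10) is bought intact in 1, the lactone is opened, and the succinimide ring arrives intact with maleimide in the last step. No carbocycle is built.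

## Forward route

**Step 1**
Reactants: 1, (+)-sclareolide
Product: 2, 2α-chlorosclareolide (equatorial Cl at labdane C2)
Conditions: N-chloro-N-tert-butyl-3,5-bis(trifluoromethyl)benzamide (1.0 equiv), Cs2CO3, PhH, visible light, 55 °C
Reagents that add atoms: N-chloro-N-tert-butyl-3,5-bis(trifluoromethyl)benzamide, CC(C)(C)N(Cl)C(=O)c1cc(cc(c1)C(F)(F)F)C(F)(F)F (Cl)
Why: Amidyl-radical C–H chlorination (HAT then Cl-atom transfer chain) picks the most accessible, least deactivated methylene (C2) and delivers Cl to the equatorial α-face, setting C2 (S); this exact substrate is precedented.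

**Step 2**
Reactants: 2, 2α-chlorosclareolide
Product: 3, 2α-chloro-13,14,15,16-tetranorlabdane-8α,12-diol
Conditions: LiBH4, THF, 0 °C → rt
Reagents that add atoms: none
Why: Hydride reduction of the γ-lactone to the diol; LiBH4 leaves the secondary chloride alone and no stereocentre is touched.

**Step 3**
Reactants: 3, the 8α,12-diol
Product: 4, 12-(tert-butyldimethylsilyloxy)-2α-chloro-13,14,15,16-tetranorlabdan-8α-ol
Conditions: TBSCl, imidazole, CH2Cl2, 0 °C → rt
Reagents that add atoms: TBSCl, CC(C)(C)[Si](C)(C)Cl
Why: Selective silylation of the primary alcohol; the hindered tertiary 8α-OH does not react.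

**Step 4**
Reactants: 4, the 12-OTBS 8α-ol
Product: 5, 12-TBSO-2α-chloro-13,14,15,16-tetranorlabd-8(17)-ene
Conditions: SOCl2, pyridine, CH2Cl2, −78 °C
Reagents that add atoms: none
Why: Chlorosulfite E2 dehydration; the equatorial 8α leaving group has no antiperiplanar ring C–H, so elimination goes to the C17 methyl (Hofmann-type) and gives mainly the exocyclic alkene, while any Δ7 isomer converges in step 5.

**Step 5**
Reactants: 5, the 8(17)-ene
Product: 6, 12-TBSO-2α-chloro-13,14,15,16-tetranorlabd-7-ene
Conditions: Co(salen-tBu,tBu)Cl (3 mol %), PhSiH3 (6 mol %), PhH, rt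
Reagents that add atoms: none
Why: Co–H MHAT radical alkene isomerisation (1,1-disubstituted → trisubstituted); back-abstraction from the C8 radical should favour the secondary C7–H over the hindered tertiary C9–H next to quaternary C10, giving the Δ7 alkene with C9 intact.

**Step 6**
Reactants: 6, the Δ7 alkene
Product: 7, 12-TBSO-2α-chloro-13,14,15,16-tetranorlabd-7-en-6-one
Conditions: CrO3, 3,5-dimethylpyrazole, CH2Cl2, −20 °C
Reagents that add atoms: chromium trioxide, O=[Cr](=O)=O (O)
Why: Cr(VI)–pyrazole allylic oxidation; C6 is the only allylic ring CH2, so the 7-en-6-one forms (as with drim-7-enes) and the trans ring fusion at C5 is retained.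

**Step 7**
Reactants: 7, the 7-en-6-one
Product: 8, 12-TBSO-2α-chloro-13,14,15,16-tetranorlabd-8(17)-en-6-one
Conditions: LDA, THF/HMPA, −78 °C; inverse quench into AcOH/THF, −78 °C
Reagents that add atoms: none
Why: Kinetic deconjugation of an enone: γ-deprotonation at the only primary site (C17 methyl; C5–H and C9–H are hindered tertiary) gives the exocyclic dienolate, and kinetic α-protonation at C7 gives the β,γ-unsaturated ketone without changing any stereocentre.

**Step 8**
Reactants: 8, the silyl ether
Product: 9, 2α-chloro-12-hydroxy-13,14,15,16-tetranorlabd-8(17)-en-6-one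
Conditions: HF·pyridine, pyridine/THF, 0 °C
Reagents that add atoms: none
Why: Buffered fluoride cleavage of the primary TBS ether; conditions are mild enough not to reconjugate the β,γ-enone.

**Step 9**
Reactants: 9, the primary alcohol
Product: 10, 2α-chloro-6-oxo-13,14,15,16-tetranorlabd-8(17)-en-12-al
Conditions: Dess–Martin periodinane, NaHCO3, CH2Cl2, 0 °C → rt
Reagents that add atoms: none
Why: Neutral buffered Dess–Martin oxidation of the primary alcohol to the aldehyde; the alkene, ketone and chloride are inert.

**Step 10**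
Reactants: 10, the keto-aldehyde; 11, maleimide (2 equiv, N-silylated in situ)
Product: 12, haterumaimide G
Conditions: 11 + BSA, THF, rt (gives N-TMS-maleimide); Ni(cod)2 (10 mol %), chiral NHC L* [(4R,5R)-1,3-bis(2-isopropylphenyl)-4,5-diphenylimidazolidin-2-ylidene, preformed from its imidazolinium BF4 salt and KHMDS] (12 mol %), Et3SiH (2 equiv), THF, 0 °C → rt; then HF·pyridine, THF, 0 °C (removes O–SiEt3 and N–SiMe3)
Reagents that add atoms: none besides reactant 11 (maleimide, O=C1C=CC(=O)N1); Et3SiH supplies only H
Why: Proposed new method: Ni(0)–NHC-catalysed enantioselective reductive (homo-aldol-type) coupling of an aldehyde with maleimide, in which η2-aldehyde and η2-maleimide on Ni(0)L* undergo oxidative cyclisation to an oxanickelacyclopentane cis-fused to the imide ring (forming C12–C13 and a Ni–C14 enolate); the aldehyde substituent sits exo on the convex face, trans to C16 across the new bond, which is the 12,13-syn relationship required, while the C2-symmetric NHC is chosen to select the aldehyde Re face (12S, hence 13R; the ligand antipode is equally available if induction is opposite), and Et3SiH σ-bond metathesis at Ni–O followed by C–H reductive elimination at C14 releases product and Ni(0); the closest known reaction type is the Ni(0)/NHC–silane reductive coupling of aldehydes with alkynes or 1,3-dienes via oxanickelacycles (and SmI2 ketyl–acrylate couplings to γ-lactones), and the hindered C6 ketone, 1,1-disubstituted alkene and secondary chloride should be poor partners for Ni(0) at rt.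

## Compound list

All decalins have 5α-H, 9α-H (side chain β) and 10β-Me.

1 | (+)-sclareolide, (3aR,5aS,9aS,9bR)-3a,6,6,9a-tetramethyldecahydronaphtho[2,1-b]furan-2(1H)-one | C[C@@]12CC[C@H]3C(C)(C)CCC[C@]3(C)[C@H]1CC(=O)O2 | starting material
2 | 2α-chlorosclareolide | C[C@@]12CC[C@H]3C(C)(C)C[C@H](Cl)C[C@]3(C)[C@H]1CC(=O)O2 | intermediate
3 | 2α-chloro-13,14,15,16-tetranorlabdane-8α,12-diol | C[C@@]1(O)CC[C@H]2C(C)(C)C[C@H](Cl)C[C@]2(C)[C@H]1CCO | intermediate
4 | 12-(tert-butyldimethylsilyloxy)-2α-chloro-13,14,15,16-tetranorlabdan-8α-ol | C[C@@]1(O)CC[C@H]2C(C)(C)C[C@H](Cl)C[C@]2(C)[C@H]1CCO[Si](C)(C)C(C)(C)C | intermediate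
5 | 12-TBSO-2α-chloro-13,14,15,16-tetranorlabd-8(17)-ene | C=C1CC[C@H]2C(C)(C)C[C@H](Cl)C[C@]2(C)[C@H]1CCO[Si](C)(C)C(C)(C)C | intermediate
6 | 12-TBSO-2α-chloro-13,14,15,16-tetranorlabd-7-ene | CC1=CC[C@H]2C(C)(C)C[C@H](Cl)C[C@]2(C)[C@H]1CCO[Si](C)(C)C(C)(C)C | intermediate
7 | 12-TBSO-2α-chloro-13,14,15,16-tetranorlabd-7-en-6-one | CC1=CC(=O)[C@H]2C(C)(C)C[C@H](Cl)C[C@]2(C)[C@H]1CCO[Si](C)(C)C(C)(C)C | intermediate
8 | 12-TBSO-2α-chloro-13,14,15,16-tetranorlabd-8(17)-en-6-one | C=C1CC(=O)[C@H]2C(C)(C)C[C@H](Cl)C[C@]2(C)[C@H]1CCO[Si](C)(C)C(C)(C)C | intermediate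
9 | 2α-chloro-12-hydroxy-13,14,15,16-tetranorlabd-8(17)-en-6-one | C=C1CC(=O)[C@H]2C(C)(C)C[C@H](Cl)C[C@]2(C)[C@H]1CCO | intermediate
10 | 2α-chloro-6-oxo-13,14,15,16-tetranorlabd-8(17)-en-12-al | C=C1CC(=O)[C@H]2C(C)(C)C[C@H](Cl)C[C@]2(C)[C@H]1CC=O | intermediate
11 | maleimide | O=C1C=CC(=O)N1 | starting material
12 | haterumaimide G, (2S,5S,9S,10R,12S,13R) | C=C1CC(=O)[C@H]2C(C)(C)C[C@H](Cl)C[C@]2(C)[C@H]1C[C@H](O)[C@H]1CC(=O)NC1=O | target

## Summary

Total steps: 10. Longest linear sequence: 10 (from (+)-sclareolide).

Three steps most likely to fail, with fallbacks: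

1. **Step 10 (proposed new Ni-catalysed aldehyde–maleimide coupling).** Risks are aldehyde hydrosilylation or Tishchenko dimerisation, simple reduction of maleimide, and low dr/ee. Fallback (known chemistry): Evans syn-aldol of 10 with the dibutylboron enolate of (R)-4-benzyl-3-(4-methoxy-4-oxobutanoyl)oxazolidin-2-one (Bu2BOTf, i-Pr2NEt, CH2Cl2, −78 → 0 °C), giving the 12S,13R syn adduct, then NH3/MeOH to close the succinimide with loss of the auxiliary.

2. **Step 7 (kinetic deconjugation).** Risks are competing C9–H or C5–H deprotonation and reconjugation. Fallback: generate the exocyclic dienolate regiospecifically by reduction rather than deprotonation. Epoxidise 7 (H2O2/NaOH), isomerise the 7,8-epoxide toward C17 to the 7-oxygenated 8(17)-en-6-one (TMSOTf/2,6-lutidine then DBU, then acetylate), and cleave the α-oxygen with SmI2/MeOH at −78 °C so that α-protonation gives 8.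

3. **Step 5 (regioselective exo → Δ7 isomerisation).** Risk is formation of the tetrasubstituted Δ8(9) alkene. Fallback: drop the Δ7 relay. Ozonolyse 5 to the 8-ketone, desaturate to the 6-en-8-one (Saegusa), install C6–OH by Cu-catalysed β-borylation/oxidation, protect, methylenate C8 (Wittig), then deprotect and oxidise C6 to reach 8.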